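**Plan** (indene numbering of the target: C1 = CHMe, C2 = C=O, C3 = CHEt, C3a, C4 = C(Et)CO2H, C5 = C(Et)(styryl), C6 = CH=, C7 = C(Et)=, C7a)

- Retrosynthesis: cut C1–C7a and C2–C3 (the cyclopentanone, excised as a propanal unit), then C5–CH= (olefination), then C4–C3a and C5–C6 (Diels–Alder), then the allene (propargyl Claisen).
- Forward: (R)-pentynol → allenic aldehyde → silyloxy vinylallene; Diels–Alder with diethylmaleic anhydride builds the cyclohexene with both quaternary carbons; the C6 oxygen lactonises onto the C4 carboxyl, which frees the C5 carboxyl for conversion into the styrene; the cyclopentanone is annulated last.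
- Enabling feature: O=C2–C1–C7a–C7=C6 is a γ,δ-unsaturated carbonyl (Claisen retron of an allyl propenyl ether with O on C6, 1,3 and cis to the C4 carboxyl), and C2–C3 with H on C3a is the hydroacylation retron of an exocyclic C3a=C3 alkene; the target is an isomer of allyl ether 17.
- Stereochemistry: one bought carbinol centre → allene axis → C4, C5 and C6 (Diels–Alder, face anti to the allene ethyl, endo) → C7a (suprafacial [3,3]) → C3a (Rh–H delivered from the C7a-tethered acyl) → C1 and C3 (thermodynamic, all-trans cyclopentanone).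

Key step: step 7

Assumption: (R)-pent-1-yn-3-ol and 2,3-diethylmaleic anhydride are taken as catalogue compounds.

**Step 1**
Reactants: 1 (R)-pent-1-yn-3-ol; 2 1,1-diethoxybutane
Product: 5 (Ra)-2-ethylhepta-3,4-dienal, via mixed acetal 3 (not isolated), via propargyl butenyl ether 4 (not isolated)
Conditions: EtCO2H (cat.), xylene, 130 °C, EtOH distilled off
Reagents that add atoms: none
Why: Acid-catalysed acetal exchange and loss of ethanol give the propargyl vinyl ether, whose [3,3] shift (propargyl Claisen rearrangement, Saucy–Marbet type) forms the C–C bond syn to the departing C–O bond, so the (R)-carbinol should be translated into the (Ra) allene axis; the C2 centre is irrelevant because it is planarised in step 2.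

**Step 2**
Reactants: 5 (Ra)-2-ethylhepta-3,4-dienal
Product: 6 (Ra)-tert-butyl{[(1E)-2-ethylhepta-1,3,4-trien-1-yl]oxy}dimethylsilane
Conditions: TBSOTf, Et3N, CH2Cl2, −78 → 0 °C
Reagents that add atoms: tert-butyldimethylsilyl trifluoromethanesulfonate, CC(C)(C)[Si](C)(C)OS(=O)(=O)C(F)(F)F
Why: Soft enolisation and O-silylation of the α-branched aldehyde should give the conjugated silyl dienol ether without touching the allene axis; the (1E) isomer (OSi anti to the allenyl arm) is expected to predominate, and it is the only isomer whose cycloadduct can lactonise in step 3.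

**Step 3**
Reactants: 6 (Ra)-tert-butyl{[(1E)-2-ethylhepta-1,3,4-trien-1-yl]oxy}dimethylsilane; 7 2,3-diethylmaleic anhydride
Product: 9 lactone acid 1,4,8-triethyl-7-oxo-2-[(E)-propylidene]-6-oxabicyclo[3.2.1]oct-3-ene-8-carboxylic acid (carboxyl syn to the lactone bridge), via silyl ether cycloadduct 8 (not isolated)
Conditions: PhMe, BHT (cat.), 70 °C; then HF·pyridine, THF, 0 °C → rt; NaHCO3 extraction
Reagents that add atoms: none
Why: Diels–Alder reaction of the electron-rich vinylallene with the Z-tetrasubstituted dienophile should occur on the diene face anti to the ethyl group of the allene terminus (axis-to-centre transfer that sets C4 and C5, cis-diethyl), with endo approach placing the C6 silyloxy group cis to the anhydride and the propylidene emerging E (ethyl syn to C7a); after fluoride cleavage the C6 hydroxyl opens the anhydride at the only carbonyl it can reach through a five-membered ring (that on C4), which differentiates the two carboxyls.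

**Step 4**
Reactants: 9 lactone acid
Product: 11 lactone aldehyde 1,4,8-triethyl-7-oxo-2-[(E)-propylidene]-6-oxabicyclo[3.2.1]oct-3-ene-8-carbaldehyde, via acid chloride 10 (not isolated)
Conditions: (COCl)2, DMF (cat.), CH2Cl2, 0 °C; then LiAlH(O-t-Bu)3, THF, −78 °C
Reagents that add atoms: none
Why: The only free carboxyl (on C5) is activated as its chloride and reduced by the hindered hydride at −78 °C (acid chloride to aldehyde reduction), conditions under which the bridged lactone and the diene should be inert.

**Step 5**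
Reactants: 11 lactone aldehyde; 12 diethyl benzylphosphonate
Product: 13 styryl lactone 1,4,8-triethyl-8-[(E)-2-phenylethenyl]-2-[(E)-propylidene]-6-oxabicyclo[3.2.1]oct-3-en-7-one
Conditions: NaH, THF, 0 → 40 °C
Reagents that add atoms: none
Why: Horner–Wadsworth–Emmons olefination of the non-enolisable neopentylic aldehyde with the benzylphosphonate anion should give the (E)-styrene, and no stereocentre can epimerise because both neighbours are quaternary.

**Step 6**
Reactants: 13 styryl lactone; 14 allyl bromide
Product: 17 allyl ether acid 1,4,6-triethyl-6-[(E)-2-phenylethenyl]-5-(prop-2-en-1-yloxy)-2-[(E)-propylidene]cyclohex-3-ene-1-carboxylic acid (1-CO2H 5-O and 6-styryl on one face), via sodium hydroxy carboxylate 15 (not isolated), via disodium alkoxide carboxylate 16 (not isolated)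
Conditions: NaOH (1.0 equiv), THF–H2O, rt; evaporate; NaH (1.1 equiv), THF, 0 °C; 14 (1.1 equiv); then aq. HCl to pH 3
Reagents that add atoms: sodium hydroxide, [Na+].[OH-]
Why: Saponification opens the lactone and the sodium alkoxide, far more nucleophilic than the sodium carboxylate in THF, undergoes Williamson O-allylation, after which relactonisation is impossible; sodium as counter-ion and 0 °C are chosen so that alkylation outruns anionic oxy-Cope cleavage of the 3-oxido-1,5-diene (C7a=C7–C6(O−)–C5–CH=CHPh).

**Step 7**
Reactants: 17 allyl ether acid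
Product: 22 CNP0420507.1 (trans-fused; all-trans cyclopentanone), via trimethylsilyl ester 18 (not isolated), via propenyl ether 19 (not isolated), via Claisen aldehyde 20 (not isolated), via cyclopentanone epimers 21 (not isolated)
Conditions: BSA, CH2Cl2, rt; [Ir(cod)Cl]2–PCy3–NaBPh4 (cat.), rt; ClCH2CH2Cl, 70 °C; [Rh(dppe)]ClO4 (cat.), 70 °C; DBU, rt; aq. citric acid
Reagents that add atoms: none
Why: After transient silylation of the acid, Ir(I) hydride isomerises only the unhindered O-allyl group to the (E)-propenyl ether, and the resulting allyl vinyl ether undergoes a suprafacial [3,3] shift (aliphatic Claisen; closest precedent the isomerisation–Claisen rearrangement of di(allyl) ethers) in which the propenyl terminus (future C1) bonds to C7a on the face that carried the C6–O bond while the ring alkene moves to C7=C6. The 2-methyl-4-alkenal so formed is closed by cationic Rh(I) through formyl C–H oxidative addition, syn hydrometalation of the exocyclic C3a=C3 alkene and C–C reductive elimination (closest precedent the tandem Claisen–hydroacylation of allyl vinyl ethers and the Rh-catalysed cyclisation of 4-pentenals). The five-membered ring is closed from a six-membered acyl-rhodacycle, formally a 5-endo-trig closure at C3 made possible by the metal. C7a is set by the C6 carbinol through the cyclic transition state, C3a by delivery of hydride from the acyl-rhodium tethered at C7a (H cis to C1, hence a trans ring fusion), and C1 and C3 by DBU equilibration to the all-trans ketone. The step needs hydride insertion into the exocyclic alkene from the α-face and not into C7=C6: the (E)-propylidene, whose ethyl is syn to C7a, forces the C7a side chain axial by A(1,3) strain and so holds rhodium under the exocyclic alkene, while C6 of the ring alkene is neopentylic and resists Rh–C bond formation.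

**Compound list**
1 | (R)-pent-1-yn-3-ol | C#C[C@H](O)CC | starting material
2 | 1,1-diethoxybutane | CCCC(OCC)OCC | starting material
3 | (3R)-3-(1-ethoxybutoxy)pent-1-yne; acetal carbon unassigned; not isolated | C#C[C@@H](CC)OC(CCC)OCC | intermediate
4 | (3R)-3-(but-1-en-1-yloxy)pent-1-yne; E/Z mixture; not isolated | C#C[C@@H](CC)OC=CCC | intermediate
5 | (Ra)-2-ethylhepta-3,4-dienal; C2 epimers | CCC([H])=[C@]=C([H])C(CC)C=O | intermediate
6 | (Ra)-tert-butyl{[(1E)-2-ethylhepta-1,3,4-trien-1-yl]oxy}dimethylsilane | CCC([H])=[C@]=C([H])/C(CC)=C/O[Si](C)(C)C(C)(C)C | intermediate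
7 | 2,3-diethylmaleic anhydride (3,4-diethylfuran-2,5-dione) | CCC1=C(CC)C(=O)OC1=O | starting material
8 | 4-[(tert-butyldimethylsilyl)oxy]-3a,5,7a-triethyl-7-[(E)-propylidene]-3a,4,7,7a-tetrahydro-2-benzofuran-1,3-dione; silyloxy cis to the anhydride ring; not isolated | C1=C(CC)[C@@H](O[Si](C)(C)C(C)(C)C)[C@@]2(CC)C(=O)OC(=O)[C@@]2(CC)/C1=C/CC | intermediate
9 | 1,4,8-triethyl-7-oxo-2-[(E)-propylidene]-6-oxabicyclo[3.2.1]oct-3-ene-8-carboxylic acid; carboxyl syn to the lactone bridge | C1=C(CC)[C@@H](O2)[C@@](CC)(C(=O)O)[C@@](CC)(C2=O)/C1=C/CC | intermediate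
10 | 8-carbonyl chloride of 9; not isolated | C1=C(CC)[C@@H](O2)[C@@](CC)(C(=O)Cl)[C@@](CC)(C2=O)/C1=C/CC | intermediate
11 | 1,4,8-triethyl-7-oxo-2-[(E)-propylidene]-6-oxabicyclo[3.2.1]oct-3-ene-8-carbaldehyde | C1=C(CC)[C@@H](O2)[C@@](CC)(C=O)[C@@](CC)(C2=O)/C1=C/CC | intermediate
12 | diethyl benzylphosphonate | CCOP(=O)(Cc1ccccc1)OCC | starting material
13 | 1,4,8-triethyl-8-[(E)-2-phenylethenyl]-2-[(E)-propylidene]-6-oxabicyclo[3.2.1]oct-3-en-7-one; styryl syn to the lactone bridge | C1=C(CC)[C@@H](O2)[C@@](CC)(/C=C/c3ccccc3)[C@@](CC)(C2=O)/C1=C/CC | intermediate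
14 | allyl bromide | C=CCBr | starting material
15 | sodium 1,4,6-triethyl-5-hydroxy-6-[(E)-2-phenylethenyl]-2-[(E)-propylidene]cyclohex-3-ene-1-carboxylate; not isolated | C1=C(CC)[C@@H](O)[C@@](CC)(/C=C/c2ccccc2)[C@@](CC)(C(=O)[O-])/C1=C/CC.[Na+] | intermediate
16 | disodium alkoxide carboxylate of 15; not isolated | C1=C(CC)[C@@H]([O-])[C@@](CC)(/C=C/c2ccccc2)[C@@](CC)(C(=O)[O-])/C1=C/CC.[Na+].[Na+] | intermediate
17 | 1,4,6-triethyl-6-[(E)-2-phenylethenyl]-5-(prop-2-en-1-yloxy)-2-[(E)-propylidene]cyclohex-3-ene-1-carboxylic acid; 1-CO2H 5-O and 6-styryl on one face | C1=C(CC)[C@@H](OCC=C)[C@@](CC)(/C=C/c2ccccc2)[C@@](CC)(C(=O)O)/C1=C/CC | intermediate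
18 | trimethylsilyl ester of 17; not isolated | C1=C(CC)[C@@H](OCC=C)[C@@](CC)(/C=C/c2ccccc2)[C@@](CC)(C(=O)O[Si](C)(C)C)/C1=C/CC | intermediate
19 | trimethylsilyl 1,4,6-triethyl-6-[(E)-2-phenylethenyl]-5-[(E)-prop-1-en-1-yloxy]-2-[(E)-propylidene]cyclohex-3-ene-1-carboxylate; not isolated | C1=C(CC)[C@@H](O/C=C/C)[C@@](CC)(/C=C/c2ccccc2)[C@@](CC)(C(=O)O[Si](C)(C)C)/C1=C/CC | intermediate
20 | trimethylsilyl 1,2,4-triethyl-5-(1-oxopropan-2-yl)-2-[(E)-2-phenylethenyl]-6-[(E)-propylidene]cyclohex-3-ene-1-carboxylate; side-chain epimers; not isolated | CCC1=C[C@](/C=C/c2ccccc2)(CC)[C@@](CC)(C(=O)O[Si](C)(C)C)/C(=C/CC)[C@H]1C(C)C=O | intermediate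
21 | trimethylsilyl ester of the trans-fused ketone; C1 and C3 epimers; not isolated | CCC1=C[C@](/C=C/c2ccccc2)(CC)[C@@](CC)(C(=O)O[Si](C)(C)C)[C@H]2[C@H]1C(C)C(=O)C2CC | intermediate
22 | CNP0420507.1: 3,4,5,7-tetraethyl-1-methyl-2-oxo-5-[(E)-2-phenylethenyl]-2,3,3a,4,5,7a-hexahydro-1H-indene-4-carboxylic acid; trans-fused; 4-CO2H 5-styryl H-3a H-1 and 3-Et on one face | CCC1=C[C@](/C=C/c2ccccc2)(CC)[C@@](CC)(C(=O)O)[C@H]2[C@H]1[C@@H](C)C(=O)[C@@H]2CC | target

**Step count and risks**
Total steps: 7. Longest linear sequence: 7 (from 1).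

Steps most likely to fail:

1. Step 7. Possible failures are decarbonylation of the acyl-rhodium hydride before it inserts the hindered trisubstituted alkene, hydride insertion into the ring alkene C6=C7, and delivery of hydride to the β-face of C3a if the C7a side chain leaves the axial position. The fallback sets out from 17 and returns at 22. Only the silylation, iridium isomerisation and thermal Claisen stages are run, and the aldehyde acid F1 is isolated after aqueous work-up. Condensation with 2-amino-3-picoline gives the aldimine F2, in which RhCl(PPh3)3 (PhMe, 130 °C) inserts into the imidoyl C–H bond as an N,N-chelate that cannot lose CO. Syn addition across the exocyclic alkene and reductive elimination give the ketimine F3, which is hydrolysed with aqueous HCl and equilibrated with DBU to 22.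

2. Step 3. Possible failures are a cycloaddition with the tetrasubstituted dienophile that is too slow to compete with decomposition of the diene, exo approach, and reaction of the minor (1Z) enol ether to an adduct that cannot lactonise. The fallback sets out from 1 and returns at 9. Johnson orthoester Claisen rearrangement of 1 with trimethyl orthobutyrate gives the allenic ester F4. LDA and TBSCl give the silyl ketene acetal F5, a 1,1-dioxygenated and much more nucleophilic vinylallene without enol ether geometry. Cycloaddition with 7 gives the mixed ketal adduct F6, which aqueous HCl in THF hydrolyses to the ketone F7. Luche reduction at −78 °C gives the C6 alcohol, whose cis isomer closes to 9 while the trans isomer is re-oxidised and recycled.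

3. Step 6. Possible failures are alkylation of the carboxylate followed by relactonisation, and anionic oxy-Cope fragmentation of the alkoxide. The fallback sets out from 13 and returns at 19, so neither a free alkoxide nor the iridium isomerisation is needed. Saponification gives 15, and TMSCl with imidazole gives the bis-silyl derivative F8. TMSOTf-catalysed exchange with propanal dimethyl acetal gives the mixed acetal F9, and elimination of methanol with TMSOTf and i-Pr2NEt gives the propenyl ether 19 as an E/Z mixture, both isomers of which rearrange.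

**Further compounds**
F1 | step 7 | 1,2,4-triethyl-5-(1-oxopropan-2-yl)-2-[(E)-2-phenylethenyl]-6-[(E)-propylidene]cyclohex-3-ene-1-carboxylic acid | CCC1=C[C@](/C=C/c2ccccc2)(CC)[C@@](CC)(C(=O)O)/C(=C/CC)[C@H]1C(C)C=O
F2 | step 7 | N-(3-methylpyridin-2-yl) aldimine of F1 | CCC1=C[C@](/C=C/c2ccccc2)(CC)[C@@](CC)(C(=O)O)/C(=C/CC)[C@H]1C(C)C=Nc3ncccc3C
F3 | step 7 | N-(3-methylpyridin-2-yl) ketimine of 22 (C1 and C3 epimers) | CCC1=C[C@](/C=C/c2ccccc2)(CC)[C@@](CC)(C(=O)O)[C@H]2[C@H]1C(C)C(=Nc3ncccc3C)C2CC
F4 | step 3 | methyl (Ra)-2-ethylhepta-3,4-dienoate | CCC([H])=[C@]=C([H])C(CC)C(=O)OC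
F5 | step 3 | (Ra)-tert-butyl[(2-ethyl-1-methoxyhepta-1,3,4-trien-1-yl)oxy]dimethylsilane | CCC([H])=[C@]=C([H])C(CC)=C(OC)O[Si](C)(C)C(C)(C)C
F6 | step 3 | 4-[(tert-butyldimethylsilyl)oxy]-3a,5,7a-triethyl-4-methoxy-7-[(E)-propylidene]-3a,4,7,7a-tetrahydro-2-benzofuran-1,3-dione | C1=C(CC)C(OC)(O[Si](C)(C)C(C)(C)C)[C@@]2(CC)C(=O)OC(=O)[C@@]2(CC)/C1=C/CC
F7 | step 3 | 3a,5,7a-triethyl-7-[(E)-propylidene]-7,7a-dihydro-2-benzofuran-1,3,4(3aH)-trione | C1=C(CC)C(=O)[C@@]2(CC)C(=O)OC(=O)[C@@]2(CC)/C1=C/CC
F8 | step 6 | trimethylsilyl 1,4,6-triethyl-6-[(E)-2-phenylethenyl]-2-[(E)-propylidene]-5-[(trimethylsilyl)oxy]cyclohex-3-ene-1-carboxylate | C1=C(CC)[C@@H](O[Si](C)(C)C)[C@@](CC)(/C=C/c2ccccc2)[C@@](CC)(C(=O)O[Si](C)(C)C)/C1=C/CC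
F9 | step 6 | trimethylsilyl 1,4,6-triethyl-5-(1-methoxypropoxy)-6-[(E)-2-phenylethenyl]-2-[(E)-propylidene]cyclohex-3-ene-1-carboxylate | C1=C(CC)[C@@H](OC(CC)OC)[C@@](CC)(/C=C/c2ccccc2)[C@@](CC)(C(=O)O[Si](C)(C)C)/C1=C/CC
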